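**Retrosynthetic overview**
- The C8 oxygen comes last, by oxidising the doubly allylic C8 methylene of a 7-acyl-6-ketone; the acyl group comes from C7 acylation with 3-phenylpropanoyl chloride (acetic acid dianion + benzyl bromide).
- The C5 quaternary centre and the C6 ketone come from a cationic 1,2-prenyl shift (pinacol type) from C6 to C5 in a 5-methyl-5,6-diol; the C6 carbinol configuration is transferred to C5.
- The diol comes from MeLi addition to an α'-hydroxy vinylogous ester, made by enantioselective enolate hydroxylation after α'-prenylation.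
- The 2H-pyran-fused vinylogous ester comes from cyclohexane-1,3-dione and 3-methylbut-2-enal.
- Ring order: the carbocycle is bought as the dione, the pyran ring is made in step 1, and no ring is formed afterwards.

Assumption: chromene numbering (O1, C2, C3, C4, C4a, C5–C8, C8a) is used throughout, and the (−)-oxaziridine is taken to give 6R by analogy with 2-alkyl-1-tetralone enolates (its commercial antipode is used if the sense proves opposite).

**Step 1**
Reactants: 1 cyclohexane-1,3-dione; 2 3-methylbut-2-enal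
Product: 3 2,2-dimethyl-7,8-dihydro-2H-chromen-5(6H)-one
Conditions: EDDA (10 mol %), MeOH, rt
Reagents that add atoms: none
Why: Knoevenagel condensation followed by oxa-6π electrocyclisation of the 1-oxatriene (formal [3+3] annulation) is a standard route to 2H-pyran-fused enones and forms no stereocentre.

**Step 2**
Reactants: 3 2,2-dimethyl-7,8-dihydro-2H-chromen-5(6H)-one; 4 1-bromo-3-methylbut-2-ene
Product: 5 rac-2,2-dimethyl-6-(3-methylbut-2-en-1-yl)-7,8-dihydro-2H-chromen-5(6H)-one
Conditions: LDA, THF, −78 °C; then 4, −78 → 0 °C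
Reagents that add atoms: none
Why: Kinetic α'-deprotonation of the vinylogous ester (Stork–Danheiser-type enolate) and SN2 alkylation with the allylic bromide; the racemic C6 centre is erased in step 3.

**Step 3**
Reactants: 5 rac-2,2-dimethyl-6-(3-methylbut-2-en-1-yl)-7,8-dihydro-2H-chromen-5(6H)-one
Product: 6 (R)-6-hydroxy-2,2-dimethyl-6-(3-methylbut-2-en-1-yl)-7,8-dihydro-2H-chromen-5(6H)-one
Conditions: KHMDS, THF, −78 °C; then (−)-(8,8-dichlorocamphorylsulfonyl)oxaziridine, −78 → −40 °C; aq NH4Cl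
Reagents that add atoms: (−)-(8,8-dichlorocamphorylsulfonyl)oxaziridine, CC1(C)[C@H]2CC[C@@]13CS(=O)(=O)N4O[C@]34C2(Cl)Cl
Why: Davis oxidation, in which the chiral N-sulfonyloxaziridine transfers oxygen to one face of the planar tetrasubstituted enolate (reagent control, as for 2-alkyl-1-tetralones) and sets C6 as R.

**Step 4**
Reactants: 6 (R)-6-hydroxy-2,2-dimethyl-6-(3-methylbut-2-en-1-yl)-7,8-dihydro-2H-chromen-5(6H)-one
Product: 8 (S)-2,2,5-trimethyl-5-(3-methylbut-2-en-1-yl)-7,8-dihydro-2H-chromen-6(5H)-one, via 5,6-diol 7 (not isolated)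
Conditions: MeLi, CeCl3, THF, −78 °C; aq NH4Cl; crude 7: CSA (10 mol %), 4 Å MS, CH2Cl2, −40 → 0 °C
Reagents that add atoms: methyllithium, [Li]C
Why: Proposed new method: an interrupted Stork–Danheiser sequence in which the organocerium adds 1,2 to the vinylogous-ester carbonyl and anhydrous acid ionises the tertiary allylic C5–OH to a cation stabilised as a 2H-pyranyl oxocarbenium; since the ring ether cannot leave and no water is present, the cation is quenched by a suprafacial 1,2-shift of the prenyl group from the adjacent carbinol carbon (C6 to C5) while C6 collapses to the ketone, so prenyl lands on the face it occupied at C6 and 6R becomes 5S; the closest known reactions are the Stork–Danheiser transposition and the type-I semipinacol (pinacol) rearrangement of tertiary α-hydroxy carbocations with allyl migration.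

**Step 5**
Reactants: 9 acetic acid; 10 benzyl bromide
Product: 11 3-phenylpropanoic acid
Conditions: LDA (2.2 equiv), THF–DMPU, 0 °C; then 10, 0 °C → rt; aq HCl
Reagents that add atoms: none
Why: C-alkylation of the acetic acid dianion with a benzylic bromide is a standard carboxylic acid α-alkylation and forms no stereocentre.

**Step 6**
Reactants: 8 (S)-2,2,5-trimethyl-5-(3-methylbut-2-en-1-yl)-7,8-dihydro-2H-chromen-6(5H)-one; 11 3-phenylpropanoic acid
Product: 13 1-[(5S)-6-hydroxy-2,2,5-trimethyl-5-(3-methylbut-2-en-1-yl)-5,8-dihydro-2H-chromen-7-yl]-3-phenylpropan-1-one, via 3-phenylpropanoyl chloride 12 (not isolated)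
Conditions: 11, (COCl)2, cat. DMF, CH2Cl2, rt, evaporate; 8, LiHMDS (2.2 equiv), toluene, 0 °C, then 12; aq NH4Cl
Reagents that add atoms: oxalyl chloride, O=C(Cl)C(=O)Cl (supplies the Cl of 12 only)
Why: Crossed Claisen-type C-acylation of the lithium enolate at C7, the only enolisable position, gives the β-diketone (drawn as its enol), whose deprotonation by the second equivalent of base drives the reaction; C5 is untouched.

**Step 7**
Reactants: 13 1-[(5S)-6-hydroxy-2,2,5-trimethyl-5-(3-methylbut-2-en-1-yl)-5,8-dihydro-2H-chromen-7-yl]-3-phenylpropan-1-one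
Product: 16 (S)-8-hydroxy-2,2,5-trimethyl-5-(3-methylbut-2-en-1-yl)-7-(3-phenylpropanoyl)-2H-chromen-6(5H)-one, via acyl dienone 14 (not isolated), via C8 carbinol 15 (not isolated)
Conditions: DDQ (2.2 equiv), 1,4-dioxane–H2O (10:1), rt
Reagents that add atoms: water, O
Why: DDQ abstracts hydride from the doubly allylic C8–H flanked by the diketone enol and the dienyl ether (as in DDQ dehydrogenation of 2-acyl ketones), water adds to C8 of the acyl dienone, and a second DDQ oxidises the carbinol to the enolised triketone (DDQ/H2O oxidation of an activated methylene); the quaternary C5 bears no H and keeps its configuration.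

**Compound list**
1 | cyclohexane-1,3-dione | O=C1CCCC(=O)C1 | starting material
2 | 3-methylbut-2-enal | CC(C)=CC=O | starting material
3 | 2,2-dimethyl-7,8-dihydro-2H-chromen-5(6H)-one | CC1(C)C=CC2=C(O1)CCCC2=O | intermediate
4 | 1-bromo-3-methylbut-2-ene | CC(C)=CCBr | starting material
5 | rac-2,2-dimethyl-6-(3-methylbut-2-en-1-yl)-7,8-dihydro-2H-chromen-5(6H)-one (racemate) | CC1(C)C=CC2=C(O1)CCC(CC=C(C)C)C2=O | intermediate
6 | (R)-6-hydroxy-2,2-dimethyl-6-(3-methylbut-2-en-1-yl)-7,8-dihydro-2H-chromen-5(6H)-one | CC1(C)C=CC2=C(O1)CC[C@@](O)(CC=C(C)C)C2=O | intermediate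
7 | (6R)-2,2,5-trimethyl-6-(3-methylbut-2-en-1-yl)-5,6,7,8-tetrahydro-2H-chromene-5,6-diol (both C5 epimers) | CC1(C)C=CC2=C(O1)CC[C@@](O)(CC=C(C)C)C2(C)O | intermediate
8 | (S)-2,2,5-trimethyl-5-(3-methylbut-2-en-1-yl)-7,8-dihydro-2H-chromen-6(5H)-one | CC(C)=CC[C@]1(C)C(=O)CCC2=C1C=CC(C)(C)O2 | intermediate
9 | acetic acid | CC(=O)O | starting material
10 | benzyl bromide | BrCc1ccccc1 | starting material
11 | 3-phenylpropanoic acid | OC(=O)CCc1ccccc1 | intermediate
12 | 3-phenylpropanoyl chloride | ClC(=O)CCc1ccccc1 | intermediate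
13 | 1-[(5S)-6-hydroxy-2,2,5-trimethyl-5-(3-methylbut-2-en-1-yl)-5,8-dihydro-2H-chromen-7-yl]-3-phenylpropan-1-one (enol form of the 7-acyl-6-ketone) | CC(C)=CC[C@]1(C)C(O)=C(C(=O)CCc2ccccc2)CC2=C1C=CC(C)(C)O2 | intermediate
14 | (S)-2,2,5-trimethyl-5-(3-methylbut-2-en-1-yl)-7-(3-phenylpropanoyl)-2H-chromen-6(5H)-one | CC(C)=CC[C@]1(C)C(=O)C(C(=O)CCc2ccccc2)=CC2=C1C=CC(C)(C)O2 | intermediate
15 | 1-[(5S)-6,8-dihydroxy-2,2,5-trimethyl-5-(3-methylbut-2-en-1-yl)-5,8-dihydro-2H-chromen-7-yl]-3-phenylpropan-1-one (both C8 epimers) | CC(C)=CC[C@]1(C)C(O)=C(C(=O)CCc2ccccc2)C(O)C2=C1C=CC(C)(C)O2 | intermediate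
16 | (S)-8-hydroxy-2,2,5-trimethyl-5-(3-methylbut-2-en-1-yl)-7-(3-phenylpropanoyl)-2H-chromen-6(5H)-one | CC(C)=CC[C@]1(C)C(=O)C(C(=O)CCc2ccccc2)=C(O)C2=C1C=CC(C)(C)O2 | target

**Totals**
Total steps: 7. Longest linear sequence: 6 (steps 1, 2, 3, 4, 6, 7).

**Three steps most likely to fail**

Step 4 (proposed new step). Risks are aromatisation of the cation by double dehydration, pyran opening by adventitious water, and loss of ee if the prenyl group ionises instead of migrating. The fallback uses known chemistry without a carbon shift; it sets out from 3 and comes back at 8. The lithium enolate of 3 is hydroxylated with racemic 2-(phenylsulfonyl)-3-phenyloxaziridine to rac-6-hydroxy-2,2-dimethyl-7,8-dihydro-2H-chromen-5(6H)-one F2. MeLi/CeCl3 addition gives 2,2,5-trimethyl-5,6,7,8-tetrahydro-2H-chromene-5,6-diol F3. Acid then effects the textbook pinacol dehydration with 1,2-hydride migration to rac-2,2,5-trimethyl-7,8-dihydro-2H-chromen-6(5H)-one F4. The thermodynamic dienolate (NaH) is trapped with allyl chloroformate as allyl 2,2,5-trimethyl-7,8-dihydro-2H-chromen-6-yl carbonate F5. Pd2(dba)3/(R)-t-Bu-PHOX decarboxylative asymmetric allylic alkylation (ligand sense assigned by analogy with 2-allyl-2-methylcyclohexanone) sets the quaternary centre in (S)-5-allyl-2,2,5-trimethyl-7,8-dihydro-2H-chromen-6(5H)-one F6. Cross-metathesis with 2-methyl-2-butene (Hoveyda–Grubbs II) gives 8.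

Step 7. Risks are dimerisation of the acyl dienone, incomplete second oxidation, and side-chain dehydrogenation. The fallback installs the C8 oxygen before the acyl group; it sets out from 8 and comes back at 16. IBX dehydrogenation gives (S)-2,2,5-trimethyl-5-(3-methylbut-2-en-1-yl)-2H-chromen-6(5H)-one F7. Weitz–Scheffer epoxidation (H2O2, NaOH) gives (5S)-7,8-epoxy-2,2,5-trimethyl-5-(3-methylbut-2-en-1-yl)-7,8-dihydro-2H-chromen-6(5H)-one F8. SmI2 opens the epoxide at the α-carbon to (5S)-8-hydroxy-2,2,5-trimethyl-5-(3-methylbut-2-en-1-yl)-7,8-dihydro-2H-chromen-6(5H)-one F9. Dess–Martin oxidation gives (S)-2,2,5-trimethyl-5-(3-methylbut-2-en-1-yl)-2H-chromene-6,8(5H,7H)-dione F10. DCC/DMAP acylation with 11 (O-acylation, then 1,3-acyl migration to C7) gives 16.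

Step 3. Risks are modest ee on this non-benzo-fused enolate and competing γ-deprotonation. The fallback replaces asymmetric induction by resolution; it sets out from 5 and comes back at 6. The enolate is hydroxylated with racemic 2-(phenylsulfonyl)-3-phenyloxaziridine, and the racemate is separated by preparative chiral SFC, keeping 6 and discarding (S)-6-hydroxy-2,2-dimethyl-6-(3-methylbut-2-en-1-yl)-7,8-dihydro-2H-chromen-5(6H)-one F1.

**Further compounds**
F1 | step 3 | (S)-6-hydroxy-2,2-dimethyl-6-(3-methylbut-2-en-1-yl)-7,8-dihydro-2H-chromen-5(6H)-one | CC1(C)C=CC2=C(O1)CC[C@](O)(CC=C(C)C)C2=O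
F2 | step 4 | rac-6-hydroxy-2,2-dimethyl-7,8-dihydro-2H-chromen-5(6H)-one | CC1(C)C=CC2=C(O1)CCC(O)C2=O
F3 | step 4 | 2,2,5-trimethyl-5,6,7,8-tetrahydro-2H-chromene-5,6-diol (racemic, diastereomer mixture) | CC1(C)C=CC2=C(O1)CCC(O)C2(C)O
F4 | step 4 | rac-2,2,5-trimethyl-7,8-dihydro-2H-chromen-6(5H)-one | CC1C(=O)CCC2=C1C=CC(C)(C)O2
F5 | step 4 | allyl 2,2,5-trimethyl-7,8-dihydro-2H-chromen-6-yl carbonate | C=CCOC(=O)OC1=C(C)C2=C(CC1)OC(C)(C)C=C2
F6 | step 4 | (S)-5-allyl-2,2,5-trimethyl-7,8-dihydro-2H-chromen-6(5H)-one | C=CC[C@]1(C)C(=O)CCC2=C1C=CC(C)(C)O2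
F7 | step 7 | (S)-2,2,5-trimethyl-5-(3-methylbut-2-en-1-yl)-2H-chromen-6(5H)-one | CC(C)=CC[C@]1(C)C(=O)C=CC2=C1C=CC(C)(C)O2
F8 | step 7 | (5S)-7,8-epoxy-2,2,5-trimethyl-5-(3-methylbut-2-en-1-yl)-7,8-dihydro-2H-chromen-6(5H)-one (epoxide diastereomers) | CC(C)=CC[C@]1(C)C(=O)C3OC3C2=C1C=CC(C)(C)O2
F9 | step 7 | (5S)-8-hydroxy-2,2,5-trimethyl-5-(3-methylbut-2-en-1-yl)-7,8-dihydro-2H-chromen-6(5H)-one (both C8 epimers) | CC(C)=CC[C@]1(C)C(=O)CC(O)C2=C1C=CC(C)(C)O2
F10 | step 7 | (S)-2,2,5-trimethyl-5-(3-methylbut-2-en-1-yl)-2H-chromene-6,8(5H,7H)-dione | CC(C)=CC[C@]1(C)C(=O)CC(=O)C2=C1C=CC(C)(C)O2
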